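- elm: starting complex 0.010 M; incoming ligand 3 equiv; leaving ligand 0.50 equiv; protic impurity 0.50 mM; the very flask that is asked about, followed so far
- flask: starting complex 0.010 M; incoming ligand 3.00 equiv; leaving ligand 0.500 equiv; protic impurity 0.500 mM; time 15 min

elm run (percent of the starting complex charged)

| time / min | complex with two exchanged / % | complex with one exchanged / % | starting complex / % |
|---|---|---|---|
| 0.833 | 20.1 | 7.0 | 19.8 |
| 1.00 | 22.6 | 6.6 | 17.2 |
| 1.33 | 24.6 | 4.7 | 13.6 |
| 2.00 | 27.1 | 3.8 | 8.7 |
| 2.50 | 28.0 | 3.8 | 7.9 |
| 3.00 | 28.3 | 3.3 | 7.3 |
| 5.00 | 26.7 | 3.7 | 6.6 |

(readings scatter by 0.5 percentage points)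

* the moment within 15 min at which there is most complex with two exchanged
* the amount of complex with two exchanged, in percent of the starting complex charged, at that time
* the first time at which complex with two exchanged reaches 19%, in the same percent, in min

- what was read earlier has a scatter of 0.5 percentage points, one standard deviation
- a reading or a percentage of complex with one exchanged counts all its forms, free or not

The slowness of this flask after its first minutes is what I read, so I follow one rate: the leak, the loss from the sum of the three complexes read. In the elm run that sum is 46.9% at 0.833 min, 38.9% at 3.00 min and 37.0% at 5.00 min. As a share of the charge, the leak is 0.0369 min⁻¹ over the first stretch and 0.00950 min⁻¹ over the second, a slowing by 3.88.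

Between the stretches, [starting complex], taken as the root of the product of each stretch's end readings, falls by 1.73. Order one asks for that factor, order two for 3.00. Through a scatter of 0.5 percentage points per reading, I take [starting complex] as the concentration that sets the leak, second order, and define the leak constant κ, the leak over the product of [starting complex] at the ends of a stretch:

κ = 0.0369 min⁻¹ / (19.8% × 7.3%) = 2.55 min⁻¹

leak = κ × [starting complex] × [starting complex]

This gives 0.100 min⁻¹ at 0.833 min and 0.0111 min⁻¹ at 5.00 min. The fall of [starting complex] by 3.00, squared, is a slowing by 9.00.

Held at that late value for the remaining 10.0 min, my rough reckoning puts the leak at 11.1% of the charge, more than the 10.3% read as starting complex and complex with one exchanged at 5.00 min in the elm run. So I expect no further rise and commit to the top of the readings, 28.3% at 3.00 min.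

The forecast gives 2.8 min, 28.2% and 0.76 min, holding that “the maximum should remain early”.

The flask peaks at 2.98 min with 27.6% and reaches 19% at 0.759 min.

    starting complex + incoming ligand ⇌ leaving ligand + complex with one exchanged (K = 0.230, k = 0.690 L mol⁻¹ s⁻¹)
    complex with one exchanged + incoming ligand ⇌ leaving ligand + complex with two exchanged (K = 3.20, k = 1.90 L mol⁻¹ s⁻¹)
    crystals ⇌ complex with one exchanged, rate k3*(cs3 - [complex with one exchanged]) while solid is left; crystals form when [complex with one exchanged] > cs3 (solubility = 3.80 mM, k = 2.80 s⁻¹)
    2 starting complex → self-condensation product (k = 2.40 L mol⁻¹ s⁻¹)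
    protic impurity + starting complex → quenched substrate (k = 16.0 L mol⁻¹ s⁻¹)

In this flask, from 2.98 min to 15.0 min, the self-condensation product, each counted as two, rises from 56.2% to 65.7%, a gain of 9.5 points. κ on the [starting complex] at those two times, 7.35% and 4.09%, gives 9.23%. The neighbour flask with 1.80 equiv of incoming ligand stands at 3.85% starting complex at 15.0 min, so κ gives it a leak of 0.00378 min⁻¹ against 0.00427 min⁻¹ in this flask at that time, with 13.0% of complex with two exchanged against 22.6%.

(All runs are calculated with made-up constants.)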